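The target in Thursday's flask reads 41.0% at 40.0 min and has stopped rising. Which option pays depends on why it stopped.

| flask | solid substrate | partner | temperature | remark | time |
|---|---|---|---|---|---|
| Thursday's | 21 mM | 0.80 equiv | 5 °C | the very flask that is asked about, followed so far |  |
| Tuesday's | 21 mM | 0.80 equiv | 11 °C | run made earlier |  |
| flask | 21 mM | 0.800 equiv | 5 °C |  | 50 min |

| run | time / min | target / % | solid substrate / % |
|---|---|---|---|
| Thursday's | 4.00 | 27.3 | 11.1 |
| Thursday's | 10.0 | 40.4 | 0 |
| Thursday's | 20.0 | 42.3 | 0 |
| Thursday's | 30.0 | 41.0 | 0 |
| Thursday's | 40.0 | 41.0 | 0.4 |
| Tuesday's | 4.00 | 27.9 | 4.6 |
| Tuesday's | 10.0 | 33.4 | 0.6 |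
| Tuesday's | 20.0 | 32.9 | 0 |
| Tuesday's | 30.0 | 32.2 | 0 |
| Tuesday's | 40.0 | 33.1 | 0 |

(each reading ± 1 percentage point)

- north: at 50 min take out 90% of the target then present, then wait 15 min
- south: at 50 min raise the temperature by 25 K, then wait 15 min
- south-west: at 50 min add partner, 100% of the amount charged, then wait 15 min
- south-east: change nothing and wait 15 min more

- target, in percent of the solid substrate first charged, at 50 min
- the option that brings most further target ("none" if no option brings more than 2 percentage points) (north / south / south-west / south-east / none)
- target present, with what was taken out counted in, in percent of the solid substrate first charged, after north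
- target present, with what was taken out counted in, in percent of the solid substrate first charged, after south-west

- percentages count the solid substrate that a species holds: one homo dimer counts as two
- solid, in amounts per volume of the solution: solid substrate
- removed target is counted in
- what was read earlier has a scatter of 1 percentage point, one standard deviation
- candidate steps: partner -> decomposed reagent; solid substrate <-> dissolved substrate; 2 solid substrate -> homo dimer; dissolved substrate + partner -> target
- at the start none of the solid substrate is in solution
- additions bring no volume worth counting

Two chemists dispute this. The first argues from the substrate. Thursday's solid reads 0% at 10.0 min, about when the target levels off. Tuesday's warmer run levels off lower, at 33.1%. She books the missing 59.0% as homo dimer, so in her view fresh partner brings under 2 percentage points, and the answer is "none".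

The second writes the balance of partner, the limiting reagent, charged at 0.800 equiv. Each partner ends either in target or as decomposed reagent. He names the capture share: the target at the plateau per equivalent of partner charged, here 0.512. Tuesday's flask reads 0.414, so in his view warmth shifts the split towards decomposition.

My own reckoning takes his side. The same share on a second dose gives 82.0% after south-west. I hold that as an upper mark, since the dose draws down the substrate it meets.

The forecast also takes his side, with a lower number. It gives 41.2% at 50 min, 41.3% after north, 69% after south-west, and south-west as best, with the words “Fresh partner meets substrate already in solution”.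

The flask gives 41.2%, 41.2% after north and 73.5% after south-west, the best option at 32 points more, while waiting brings 0 points. The forecast stands. At 50.0 min the flask holds 46.7% dissolved substrate and 0% partner, so what it lacks is partner.

    partner → decomposed reagent (k = 0.153 min⁻¹, Ea = 82.0 kJ mol⁻¹)
    solid substrate ⇌ dissolved substrate, rate k2*(cs2 - [dissolved substrate]) while solid is left; crystals form when [dissolved substrate] > cs2 (solubility = 11.0 mM, k = 1.75 min⁻¹)
    2 solid substrate → homo dimer (k = 4.38 M⁻¹ min⁻¹, Ea = 50.0 kJ mol⁻¹)
    dissolved substrate + partner → target (k = 18.9 M⁻¹ min⁻¹, Ea = 49.0 kJ mol⁻¹)
    (constants at 5 °C)

The two partner-consuming steps run side by side: half of the target step's turnover is done by 2.58 min, and half of the decomposition's by 2.06 min. By 50 min, c(decomposed reagent) is 8.15 mM, which is 0.485 of the partner charge, the complement of the capture share 0.512. The first chemist's homo dimer is there, but in a smaller share than she booked: in this flask it reads 12.1% at 5.00 min, with solid substrate at 5.51%, and 12.1% at 50.0 min, less than the 46.7% of dissolved substrate then. The second dose captures 0.404. For a neighbour charged with 0.480 equiv of partner, the capture share gives 24.6% target, and the neighbour computes to 25.1%.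

The readings were computed with constants of no real substance; scatter was added.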